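## Retrosynthetic overview

1. Last C–C bond: Stille coupling of a core C4 (E)-vinylstannane with the east (2E,4E)-5-bromodienamide of 2-amino-3-hydroxycyclopentenone.
2. C2–N bond: copper-catalysed N-vinylation of the west (2E,4E,6R)-dienamide (Evans methylation sets C6') with the core α-iodoenone.
3. Core stereocentres C4/C5 (cis-diol): proposed new catalytic desymmetrising boronate oxa-Michael addition on the achiral p-quinol 4-hydroxy-4-(silylethynyl)cyclohexa-2,5-dienone, made from p-benzoquinone monoketal and a lithium acetylide.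
4. Rings: both carbocycles are bought (quinone monoketal, cyclopentane-1,3-dione). Only temporary heterocycles are formed, first the 1,3,2-dioxaborolane of the key step, then the acetonide dioxolane, and both are removed before the end.

Assumption: the epi-quinidine-derived thiourea is taken to deliver the (4R,5R)-diol 24; if the sense of induction is opposite, the pseudo-enantiomeric epi-quinine-derived catalyst is used and nothing else changes.

Note on descriptors: the ring carbinol carbon is R while it carries the alkynyl or stannylvinyl group and S in the target (trienyl group). This is a CIP priority change only; the geometry (both OH groups on the same face) is unchanged from step 12 onward.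

## West fragment

Step 1
Reactants: 1 (4R)-4-benzyl-1,3-oxazolidin-2-one; 2 hexanoyl chloride
Product: 3 (4R)-4-benzyl-3-hexanoyl-1,3-oxazolidin-2-one
Conditions: n-BuLi, THF, −78 °C; then 2, −78 → 0 °C
Reagents that add atoms: none
Why: N-acylation of the lithiated oxazolidinone by the acid chloride (Evans auxiliary loading) is fast and clean, and no stereocentre is formed.

Step 2
Reactants: 3 (4R)-4-benzyl-3-hexanoyl-1,3-oxazolidin-2-one
Product: 4 (4R)-4-benzyl-3-[(2R)-2-methylhexanoyl]-1,3-oxazolidin-2-one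
Conditions: NaN(SiMe3)2, THF, −78 °C; MeI, −78 °C
Reagents that add atoms: iodomethane, CI
Why: Evans asymmetric alkylation, in which the chelated sodium Z-enolate is methylated on the face away from the benzyl group, so the (R)-auxiliary gives the (2R)-2-methylhexanoyl unit (expected dr about 93:7, minor isomer removed by chromatography).

Step 3
Reactants: 4 (4R)-4-benzyl-3-[(2R)-2-methylhexanoyl]-1,3-oxazolidin-2-one
Product: 5 (2R)-2-methylhexan-1-ol
Conditions: LiBH4, H2O (1 equiv), Et2O, 0 °C
Reagents that add atoms: none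
Why: Reductive auxiliary cleavage, where borohydride attacks the exocyclic imide carbonyl selectively and releases the primary alcohol without touching the α-stereocentre.

Step 4
Reactants: 5 (2R)-2-methylhexan-1-ol; 6 2-(triphenylphosphoranylidene)propanal
Product: 8 (2E,4R)-2,4-dimethyloct-2-enal, via (2R)-2-methylhexanal 7 (not isolated)
Conditions: Dess–Martin periodinane, CH2Cl2, 0 °C → rt; filter, concentrate cold; then 6, toluene, 70 °C
Reagents that add atoms: none
Why: Dess–Martin oxidation gives the volatile, epimerisable aldehyde, which is trapped at once in a Wittig olefination with the stabilised formyl ylide, reliably E-selective for trisubstituted enals and leaving the existing stereocentre untouched.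

Step 5
Reactants: 8 (2E,4R)-2,4-dimethyloct-2-enal; 9 diethyl (2-amino-2-oxoethyl)phosphonate
Product: 10 (2E,4E,6R)-4,6-dimethyldeca-2,4-dienamide
Conditions: 9, NaH, THF, 0 °C; then 8, 0 °C → rt
Reagents that add atoms: none
Why: Horner–Wadsworth–Emmons olefination with the stabilised carbamoylmethylphosphonate anion gives the (2E)-alkene and installs the primary amide directly, and the weakly basic anion does not deprotonate the γ-stereocentre.

## East fragment

Step 6
Reactants: 11 cyclopentane-1,3-dione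
Product: 12 2-(hydroxyimino)cyclopentane-1,3-dione
Conditions: NaNO2, aq. HCl, 0 °C
Reagents that add atoms: sodium nitrite, [Na+].[O-]N=O
Why: C-nitrosation of the strongly enolised 1,3-dione at C2 by nitrous acid, followed by tautomerisation to the oxime (nitrosation of an active methylene compound).

Step 7
Reactants: 12 2-(hydroxyimino)cyclopentane-1,3-dione
Product: 13 2-amino-3-hydroxycyclopent-2-en-1-one hydrochloride
Conditions: H2 (1 atm), 10% Pd/C, HCl, EtOH, rt
Reagents that add atoms: hydrogen chloride, Cl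
Why: Catalytic hydrogenation of the oxime in acidic ethanol gives the primary amine, trapped as its hydrochloride so that the α-amino diketone cannot self-condense.

Step 8
Reactants: 14 potassium (1E,3E)-5-oxopenta-1,3-dien-1-olate (glutaconaldehyde potassium salt, KOCH=CH–CH=CH–CHO)
Product: 15 (2E,4E)-5-bromopenta-2,4-dienal
Conditions: Ph3PBr2, CH2Cl2, 0 °C → rt
Reagents that add atoms: dibromotriphenylphosphorane, BrP(Br)(c1ccccc1)(c1ccccc1)c1ccccc1
Why: Appel-type deoxybromination of the vinylogous formate, in which O-phosphonium formation and vinylogous addition–elimination of bromide give the thermodynamically favoured (2E,4E)-bromodienal.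

Step 9
Reactants: 15 (2E,4E)-5-bromopenta-2,4-dienal
Product: 16 (2E,4E)-5-bromopenta-2,4-dienoic acid
Conditions: NaClO2, NaH2PO4, 2-methylbut-2-ene, t-BuOH–H2O, 0 °C → rt
Reagents that add atoms: sodium chlorite, [Na+].[O-]Cl=O
Why: Pinnick oxidation converts the enal to the acid without touching the vinyl bromide or isomerising the diene, since the alkene scavenger removes hypochlorous acid.

Step 10
Reactants: 16 (2E,4E)-5-bromopenta-2,4-dienoic acid; 13 2-amino-3-hydroxycyclopent-2-en-1-one hydrochloride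
Product: 18 (2E,4E)-5-bromo-N-(2-hydroxy-5-oxocyclopent-1-en-1-yl)penta-2,4-dienamide, via acid chloride 17 (not isolated)
Conditions: (COCl)2, DMF (cat.), CH2Cl2, 0 °C → rt; evaporate; then 13, Et3N, THF, 0 °C → rt
Reagents that add atoms: none
Why: Amide formation through the acid chloride, where the freed 2-amino dione is N-acylated and any O-acyl enol ester transfers its acyl group to nitrogen under the basic conditions, giving the hydrogen-bonded enol amide.

## Core and endgame

Step 11
Reactants: 19 4,4-dimethoxycyclohexa-2,5-dien-1-one; 20 ethynyl(trimethyl)silane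
Product: 22 4-hydroxy-4-[(trimethylsilyl)ethynyl]cyclohexa-2,5-dien-1-one, via dimethyl ketal carbinol 21 (not isolated)
Conditions: 20, n-BuLi, THF, −78 °C; then 19, −78 °C; then AcOH–H2O–THF, rt
Reagents that add atoms: water, O
Why: 1,2-Addition of LiC≡CSiMe3 to the ketone of the quinone monoketal followed by mild acid ketal hydrolysis (much faster than ionisation of the carbinol) gives the p-quinol, which has a mirror plane and no stereocentre.

Step 12
Reactants: 22 4-hydroxy-4-[(trimethylsilyl)ethynyl]cyclohexa-2,5-dien-1-one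
Product: 24 (4R,5R)-4,5-dihydroxy-4-[(trimethylsilyl)ethynyl]cyclohex-2-en-1-one, via cyclic phenylboronate 23 (not isolated)
Conditions: PhB(OH)2 (1.2 equiv), N-[3,5-bis(trifluoromethyl)phenyl]-N′-[(9R)-6′-methoxycinchonan-9-yl]thiourea (10 mol %), 4 Å MS, toluene, 0 °C → rt; then pinacol (3 equiv), rt
Reagents that add atoms: phenylboronic acid, OB(O)c1ccccc1
Why: Proposed new method: a bifunctional amine–thiourea-catalysed boronate oxa-Michael desymmetrisation of a prochiral p-quinol, in which the tertiary OH condenses reversibly with the boronic acid to a hemiester, the quinuclidine nitrogen binds boron to make a nucleophilic hydroxyboronate while the thiourea hydrogen-bonds the dienone carbonyl, and the B–OH oxygen is delivered 5-exo-trig to only one of the two enantiotopic β-carbons; the dioxaborolane can only be cis-fused, so the catalyst has to choose the enone arm only and C4 and C5 are set together (pinacol then frees the diol, whose C5 oxygen comes from the boronic acid), the closest known reaction types being the amine–thiourea-catalysed oxa-Michael addition of boronic acid hemiesters of acyclic γ-hydroxy enones and the chiral-acid acetalisation/oxa-Michael desymmetrisation of p-quinols, neither of which has, to my knowledge, been shown as a group-selective boronate delivery on a cyclohexadienone with a tertiary alkynyl carbinol.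

Step 13
Reactants: 24 (4R,5R)-4,5-dihydroxy-4-[(trimethylsilyl)ethynyl]cyclohex-2-en-1-one
Product: 25 (3aR,7aR)-2,2-dimethyl-7a-[(trimethylsilyl)ethynyl]-3a,7a-dihydro-1,3-benzodioxol-5(4H)-one
Conditions: Me2C(OMe)2, PPTS (cat.), CH2Cl2, rt
Reagents that add atoms: 2,2-dimethoxypropane, COC(C)(C)OC
Why: Acid-catalysed transketalisation to the acetonide is favourable for a cis-1,2-diol and ties up both hydroxyls so that the β-oxy ketone cannot dehydrate in the later basic step.

Step 14
Reactants: 25 (3aR,7aR)-2,2-dimethyl-7a-[(trimethylsilyl)ethynyl]-3a,7a-dihydro-1,3-benzodioxol-5(4H)-one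
Product: 26 (3aR,7aR)-6-iodo-2,2-dimethyl-7a-[(trimethylsilyl)ethynyl]-3a,7a-dihydro-1,3-benzodioxol-5(4H)-one
Conditions: I2, DMAP (cat.), pyridine–CH2Cl2 (1:1), 0 °C → rt
Reagents that add atoms: iodine, II
Why: α-Iodination of the enone by conjugate addition of pyridine, iodination of the enolate and elimination (Baylis–Hillman-type addition–elimination) functionalises only the vinylic α-carbon, and the alkynylsilane, acetonide and both stereocentres are inert.

Step 15
Reactants: 26 (3aR,7aR)-6-iodo-2,2-dimethyl-7a-[(trimethylsilyl)ethynyl]-3a,7a-dihydro-1,3-benzodioxol-5(4H)-one; 10 (2E,4E,6R)-4,6-dimethyldeca-2,4-dienamide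
Product: 27 (2E,4E,6R)-N-[(3aR,7aR)-2,2-dimethyl-5-oxo-7a-[(trimethylsilyl)ethynyl]-3a,4,5,7a-tetrahydro-1,3-benzodioxol-6-yl]-4,6-dimethyldeca-2,4-dienamide
Conditions: CuI (10 mol %), MeNHCH2CH2NHMe (20 mol %), Cs2CO3, THF, 55 °C
Reagents that add atoms: none
Why: Copper-catalysed Goldberg-type N-vinylation of the primary amide by the vinyl iodide forms the C2–N bond; the alkyne is silyl-capped to prevent copper acetylide chemistry, and any reversible retro-oxa-Michael opening at C5 can only reclose cis because C4 is fixed.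

Step 16
Reactants: 27 (2E,4E,6R)-N-[(3aR,7aR)-2,2-dimethyl-5-oxo-7a-[(trimethylsilyl)ethynyl]-3a,4,5,7a-tetrahydro-1,3-benzodioxol-6-yl]-4,6-dimethyldeca-2,4-dienamide
Product: 28 (2E,4E,6R)-N-[(3aR,7aR)-7a-ethynyl-2,2-dimethyl-5-oxo-3a,4,5,7a-tetrahydro-1,3-benzodioxol-6-yl]-4,6-dimethyldeca-2,4-dienamide
Conditions: Bu4NF, AcOH (1:1), THF, 0 °C
Reagents that add atoms: none
Why: Fluoride-induced protodesilylation of the alkynylsilane is fast, and the acetic acid buffer avoids base-induced β-elimination of the β-oxy ketone.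

Step 17
Reactants: 28 (2E,4E,6R)-N-[(3aR,7aR)-7a-ethynyl-2,2-dimethyl-5-oxo-3a,4,5,7a-tetrahydro-1,3-benzodioxol-6-yl]-4,6-dimethyldeca-2,4-dienamide
Product: 29 (2E,4E,6R)-N-[(3R,4R)-3-ethynyl-3,4-dihydroxy-6-oxocyclohex-1-en-1-yl]-4,6-dimethyldeca-2,4-dienamide
Conditions: CF3CO2H–H2O–CH2Cl2, 0 °C → rt
Reagents that add atoms: none
Why: Acid-catalysed acetonide hydrolysis frees the cis-diol before tin is introduced (vinylstannanes do not survive acid), and the electron-poor carbinol flanked by enone and alkyne resists ionisation.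

Step 18
Reactants: 29 (2E,4E,6R)-N-[(3R,4R)-3-ethynyl-3,4-dihydroxy-6-oxocyclohex-1-en-1-yl]-4,6-dimethyldeca-2,4-dienamide
Product: 30 (2E,4E,6R)-N-[(3R,4R)-3,4-dihydroxy-6-oxo-3-[(E)-2-(tributylstannyl)ethenyl]cyclohex-1-en-1-yl]-4,6-dimethyldeca-2,4-dienamide
Conditions: PdCl2(PPh3)2 (5 mol %), Bu3SnH (1.2 equiv, slow addition), THF, 0 °C
Reagents that add atoms: tributylstannane, CCCC[SnH](CCCC)CCCC
Why: Palladium-catalysed syn-hydrostannation of the terminal alkyne puts tin on the unhindered terminal carbon (the quaternary propargylic centre disfavours the internal isomer) and gives the (E)-vinylstannane, alkyne insertion being much faster than conjugate reduction of the amido enone.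

Step 19
Reactants: 30 (2E,4E,6R)-N-[(3R,4R)-3,4-dihydroxy-6-oxo-3-[(E)-2-(tributylstannyl)ethenyl]cyclohex-1-en-1-yl]-4,6-dimethyldeca-2,4-dienamide; 18 (2E,4E)-5-bromo-N-(2-hydroxy-5-oxocyclopent-1-en-1-yl)penta-2,4-dienamide
Product: 31 (2E,4E,6R)-N-[(3S,4R)-3,4-dihydroxy-3-[(1E,3E,5E)-7-[(2-hydroxy-5-oxocyclopent-1-en-1-yl)amino]-7-oxohepta-1,3,5-trien-1-yl]-6-oxocyclohex-1-en-1-yl]-4,6-dimethyldeca-2,4-dienamide
Conditions: PdCl2(MeCN)2 (10 mol %), DMF, rt, dark
Reagents that add atoms: none
Why: Stille cross-coupling of the (E)-vinylstannane with the (E,E)-bromodiene proceeds with retention at both partners under neutral, base-free conditions that tolerate the free diol, the enol and the β-hydroxy ketone, giving the (E,E,E)-triene of the target.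

## Compound list

1 | (4R)-4-benzyl-1,3-oxazolidin-2-one | O=C1N[C@H](Cc2ccccc2)CO1 | starting material
2 | hexanoyl chloride | CCCCCC(Cl)=O | starting material
3 | (4R)-4-benzyl-3-hexanoyl-1,3-oxazolidin-2-one | CCCCCC(=O)N1[C@H](Cc2ccccc2)COC1=O | intermediate
4 | (4R)-4-benzyl-3-[(2R)-2-methylhexanoyl]-1,3-oxazolidin-2-one | CCCC[C@@H](C)C(=O)N1[C@H](Cc2ccccc2)COC1=O | intermediate
5 | (2R)-2-methylhexan-1-ol | CCCC[C@@H](C)CO | intermediate
6 | 2-(triphenylphosphoranylidene)propanal | CC(C=O)=P(c1ccccc1)(c1ccccc1)c1ccccc1 | starting material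
7 | (2R)-2-methylhexanal | CCCC[C@@H](C)C=O | intermediate
8 | (2E,4R)-2,4-dimethyloct-2-enal | CCCC[C@@H](C)/C=C(C)/C=O | intermediate
9 | diethyl (2-amino-2-oxoethyl)phosphonate | CCOP(=O)(CC(N)=O)OCC | starting material
10 | (2E,4E,6R)-4,6-dimethyldeca-2,4-dienamide | CCCC[C@@H](C)/C=C(C)/C=C/C(N)=O | intermediate
11 | cyclopentane-1,3-dione | O=C1CCC(=O)C1 | starting material
12 | 2-(hydroxyimino)cyclopentane-1,3-dione | ON=C1C(=O)CCC1=O | intermediate
13 | 2-amino-3-hydroxycyclopent-2-en-1-one hydrochloride | NC1=C(O)CCC1=O.Cl | intermediate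
14 | potassium (1E,3E)-5-oxopenta-1,3-dien-1-olate | [K+].[O-]/C=C/C=C/C=O | starting material
15 | (2E,4E)-5-bromopenta-2,4-dienal | Br/C=C/C=C/C=O | intermediate
16 | (2E,4E)-5-bromopenta-2,4-dienoic acid | Br/C=C/C=C/C(O)=O | intermediate
17 | (2E,4E)-5-bromopenta-2,4-dienoyl chloride | Br/C=C/C=C/C(Cl)=O | intermediate
18 | (2E,4E)-5-bromo-N-(2-hydroxy-5-oxocyclopent-1-en-1-yl)penta-2,4-dienamide | Br/C=C/C=C/C(=O)NC1=C(O)CCC1=O | intermediate
19 | 4,4-dimethoxycyclohexa-2,5-dien-1-one | COC1(OC)C=CC(=O)C=C1 | starting material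
20 | ethynyl(trimethyl)silane | C#C[Si](C)(C)C | starting material
21 | 4,4-dimethoxy-1-[(trimethylsilyl)ethynyl]cyclohexa-2,5-dien-1-ol | COC1(OC)C=CC(O)(C#C[Si](C)(C)C)C=C1 | intermediate
22 | 4-hydroxy-4-[(trimethylsilyl)ethynyl]cyclohexa-2,5-dien-1-one | O=C1C=CC(O)(C#C[Si](C)(C)C)C=C1 | intermediate
23 | (3aR,7aR)-2-phenyl-7a-[(trimethylsilyl)ethynyl]-3a,7a-dihydro-1,3,2-benzodioxaborol-5(4H)-one | C1=C[C@@](O2)(C#C[Si](C)(C)C)[C@H](OB2c3ccccc3)CC1=O | intermediate
24 | (4R,5R)-4,5-dihydroxy-4-[(trimethylsilyl)ethynyl]cyclohex-2-en-1-one | C1=C[C@@](O)(C#C[Si](C)(C)C)[C@H](O)CC1=O | intermediate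
25 | (3aR,7aR)-2,2-dimethyl-7a-[(trimethylsilyl)ethynyl]-3a,7a-dihydro-1,3-benzodioxol-5(4H)-one | C1=C[C@@](O2)(C#C[Si](C)(C)C)[C@H](OC2(C)C)CC1=O | intermediate
26 | (3aR,7aR)-6-iodo-2,2-dimethyl-7a-[(trimethylsilyl)ethynyl]-3a,7a-dihydro-1,3-benzodioxol-5(4H)-one | IC1=C[C@@](O2)(C#C[Si](C)(C)C)[C@H](OC2(C)C)CC1=O | intermediate
27 | (2E,4E,6R)-N-[(3aR,7aR)-2,2-dimethyl-5-oxo-7a-[(trimethylsilyl)ethynyl]-3a,4,5,7a-tetrahydro-1,3-benzodioxol-6-yl]-4,6-dimethyldeca-2,4-dienamide | CCCC[C@@H](C)/C=C(C)/C=C/C(=O)NC1=C[C@@](O2)(C#C[Si](C)(C)C)[C@H](OC2(C)C)CC1=O | intermediate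
28 | (2E,4E,6R)-N-[(3aR,7aR)-7a-ethynyl-2,2-dimethyl-5-oxo-3a,4,5,7a-tetrahydro-1,3-benzodioxol-6-yl]-4,6-dimethyldeca-2,4-dienamide | CCCC[C@@H](C)/C=C(C)/C=C/C(=O)NC1=C[C@@](O2)(C#C)[C@H](OC2(C)C)CC1=O | intermediate
29 | (2E,4E,6R)-N-[(3R,4R)-3-ethynyl-3,4-dihydroxy-6-oxocyclohex-1-en-1-yl]-4,6-dimethyldeca-2,4-dienamide | CCCC[C@@H](C)/C=C(C)/C=C/C(=O)NC1=C[C@@](O)(C#C)[C@H](O)CC1=O | intermediate
30 | (2E,4E,6R)-N-[(3R,4R)-3,4-dihydroxy-6-oxo-3-[(E)-2-(tributylstannyl)ethenyl]cyclohex-1-en-1-yl]-4,6-dimethyldeca-2,4-dienamide | CCCC[C@@H](C)/C=C(C)/C=C/C(=O)NC1=C[C@@](O)(/C=C/[Sn](CCCC)(CCCC)CCCC)[C@H](O)CC1=O | intermediate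
31 | (2E,4E,6R)-N-[(3S,4R)-3,4-dihydroxy-3-[(1E,3E,5E)-7-[(2-hydroxy-5-oxocyclopent-1-en-1-yl)amino]-7-oxohepta-1,3,5-trien-1-yl]-6-oxocyclohex-1-en-1-yl]-4,6-dimethyldeca-2,4-dienamide | CCCC[C@@H](C)/C=C(C)/C=C/C(=O)NC1=C[C@@](O)(/C=C/C=C/C=C/C(=O)NC2=C(O)CCC2=O)[C@H](O)CC1=O | target

## Step count and risk

Total step count: 19. Longest linear sequence: 10 steps (steps 1–5, then 15–19); the core branch from 19 is 9 steps and the east branch joins in the last step.

Three steps most likely to fail:

Step 12 (the proposed new desymmetrisation). The hindered tertiary carbinol may form the boronic hemiester slowly, the catalyst may not discriminate the two enone arms well enough, and reversibility could erode the ee. The fallback uses known chemistry and sets out from 22. A chiral BINOL-phosphoric-acid-catalysed hemiacetalisation/oxa-Michael cascade of 22 with 3-methylbutanal ((R)-TRIP or its antipode as required, toluene, rt) gives the cis-fused 2-isobutyl dioxolane acetal F1. Hydrolysis of the acetal (CF3CO2H–H2O–CH2Cl2, 0 °C) then gives the diol, and the route is rejoined at 24.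

Step 15 (copper-catalysed amidation of the α-iodoenone). The iodide sits next to a quaternary centre, and the carbonate base can trigger β-elimination at C5 or partial desilylation. The fallback sets out from 25 and 8 and builds the C–N bond without a metal coupling. Nucleophilic epoxidation of 25 (t-BuOOH, DBU, CH2Cl2) gives the α,β-epoxy ketone F2. Opening at the α-carbon with NaN3/NH4Cl (DMF–H2O) and loss of the β-hydroxyl gives the 6-azido enone F3. Staudinger reduction (PPh3, THF, then H2O) gives the 6-amino enone F4. Carbodiimide acylation with (diethoxyphosphoryl)acetic acid gives the phosphonoacetamide F5. A Horner–Wadsworth–Emmons reaction of F5 with enal 8 (LiCl, DBU, MeCN) forms the (2E)-alkene, and the route is rejoined at 27.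

Step 18 (hydrostannation). Some internal stannane, palladium hydride conjugate reduction of the amido enone, or protodestannylation on silica can lower the yield. The fallback sets out from 29 and 18 and avoids tin altogether. Sonogashira coupling of 29 with 18 (Pd(PPh3)4, CuI, i-Pr2NH, THF, rt) gives the dienyne F6. Ruthenium-catalysed trans-hydrosilylation ([Cp*Ru(MeCN)3]PF6, (EtO)3SiH, CH2Cl2, 0 °C) gives the (Z)-vinylsilane F7. Protodesilylation with retention (AgF, THF–MeOH–H2O, dark) turns the alkyne into the (E)-alkene overall and arrives directly at 31.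

Further compounds

F1 | step 12 | (3aR,7aR)-2-(2-methylpropyl)-7a-[(trimethylsilyl)ethynyl]-3a,7a-dihydro-1,3-benzodioxol-5(4H)-one (2-isobutyl dioxolane acetal, acetal carbon unassigned) | C1=C[C@@](O2)(C#C[Si](C)(C)C)[C@H](OC2CC(C)C)CC1=O
F2 | step 15 | α,β-epoxy ketone: 6,7-epoxide of 25 (ring-fusion centres as in 25, epoxide face unassigned) | C14OC4[C@@](O2)(C#C[Si](C)(C)C)[C@H](OC2(C)C)CC1=O
F3 | step 15 | 6-azido enone: (3aR,7aR)-6-azido-2,2-dimethyl-7a-[(trimethylsilyl)ethynyl]-3a,7a-dihydro-1,3-benzodioxol-5(4H)-one | [N-]=[N+]=NC1=C[C@@](O2)(C#C[Si](C)(C)C)[C@H](OC2(C)C)CC1=O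
F4 | step 15 | 6-amino enone: (3aR,7aR)-6-amino-2,2-dimethyl-7a-[(trimethylsilyl)ethynyl]-3a,7a-dihydro-1,3-benzodioxol-5(4H)-one | NC1=C[C@@](O2)(C#C[Si](C)(C)C)[C@H](OC2(C)C)CC1=O
F5 | step 15 | phosphonoacetamide: diethyl [2-[[(3aR,7aR)-2,2-dimethyl-5-oxo-7a-[(trimethylsilyl)ethynyl]-3a,4,5,7a-tetrahydro-1,3-benzodioxol-6-yl]amino]-2-oxoethyl]phosphonate | CCOP(=O)(OCC)CC(=O)NC1=C[C@@](O2)(C#C[Si](C)(C)C)[C@H](OC2(C)C)CC1=O
F6 | step 18 | dienyne: analogue of 31 with a triple bond in place of the ring-proximal alkene of the triene | CCCC[C@@H](C)/C=C(C)/C=C/C(=O)NC1=C[C@@](O)(C#C/C=C/C=C/C(=O)NC2=C(O)CCC2=O)[C@H](O)CC1=O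
F7 | step 18 | (Z)-vinylsilane: analogue of 31 bearing a triethoxysilyl group on the second triene carbon, cis to the ring | CCCC[C@@H](C)/C=C(C)/C=C/C(=O)NC1=C[C@@](O)(/C=C(\[Si](OCC)(OCC)OCC)/C=C/C=C/C(=O)NC2=C(O)CCC2=O)[C@H](O)CC1=O
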